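## The problem

The target is a 2-arylbenzofuran. Ring A is phloroglucinol-derived, with free hydroxyls at C4 and C6 and a 1,1-dimethylallyl (2-methylbut-3-en-2-yl) group at C7. C2 carries ring B, a 5-hydroxy-3-methoxyphenyl group with a prenyl (3-methylbut-2-enyl) chain at C2'. The target has no stereocentre, so the difficulties are regiochemical: the reverse-prenyl group must sit at C7 (between O1 and the C6 oxygen) and not at C5, the prenyl group must sit at C2' between the methoxy-bearing carbon and the carbon bonded to the furan, and the two ring B oxygens must end up different. Three features rule out rough treatment. The trisubstituted prenyl alkene is sensitive to acid, electrophilic oxidants and hydrogenation. The 1,1-dimethylallyl group has an ortho hydroxyl at C6, which adds to the alkene under acid or heat. The triphenol is electron-rich and easily oxidised. Hydrogenolysis and Lewis-acid ether cleavage are therefore excluded and the last deprotection must be neutral. The C2–C1' bond is flanked by the ortho prenyl group, which speaks against forming it late by cross-coupling. The feature that makes the key step possible is that the furan chain O1–C2–C3 with C3 bonded to C3a becomes the O1–C2–C3–C4 chain of a flavanone when one carbon is inserted between C3 and C3a; because C3 carries only hydrogen, that carbon can later leave as a carboxyl group. C3a is ortho, ortho and para to three oxygens (on C4, C7a and C6), so ring A should be an excellent migrating group in a 1,2-shift from the carbonyl carbon to the alpha carbon. Two stereocentres (C2 and C3 of a dihydrobenzofuran) appear only in passing; C2 controls C3, and both are erased on aromatisation.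

## Retrosynthesis

**Target 25 to tris(allyl ether) 24.** The three phenolic O–H bonds are traced back to O–allyl bonds. Allyl is preferred to benzyl (hydrogenolysis would reduce the alkenes), to methoxymethyl (acid removal next to the reverse-prenyl group, and no survival in acidic orthoformate) and to methyl (no selective removal beside the ring B methoxy group). The forward reaction only needs zerovalent palladium to ionise O-allyl groups and leave the two C-bound allylic groups alone.

**Benzofuran 24 to dihydrobenzofuran ester 19.** A carboxyl carbon is put back on C3 (acid 23, methyl ester 22) and the C2–C3 double bond is traced back to the 3-phenylselanyl ester 20 and then to the saturated trans ester 19. This costs four forward steps (selenation, selenoxide elimination, saponification, protodecarboxylation), but each is a standard operation, and 19 is exactly the product type of a flavanone ring contraction. A direct dehydrogenation with a quinone oxidant would be shorter but would endanger the doubly activated benzylic position of the prenyl group.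

**Ester 19 to flavanone 16 (key disconnection).** The C3–C3a bond is cut and C3a is reattached to the ester carbon, which becomes the C4 carbonyl of flavanone 16. This exchanges a 2,3-disubstituted dihydrobenzofuran for a flavanone that is assembled from two aromatic building blocks in two steps, and it fixes the benzofuran regiochemistry through the flavanone. The forward reaction must make ring A, not ring B, migrate, and the oxidant must choose the enol ether over three kinds of alkene.

**Flavanone 16 to ketone 6 and aldehyde 14.** The O1–C2 bond is cut to chalcone 15 (oxa-Michael) and the enone double bond is cut to acetophenone 6 and aldehyde 14 (Claisen–Schmidt). This is the most convergent cut: both halves carry all their substituents, and the only phenol left free in 6 is the one that becomes O1.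

**Ketone 6 to 2',4',6'-trihydroxyacetophenone 1.** The two O–allyl bonds are cut to triol 4. The C3–C bond to the 1,1-dimethylallyl group is traced by an aromatic Claisen rearrangement to the 4-O-prenyl ether 3, made from 1 and prenyl bromide 2. Placing the prenyl ether on the 4-oxygen is essential: its two ortho carbons are equivalent, and the para carbon bears the acetyl group, so no relay to a linear prenyl isomer can aromatise. The allyl groups (from allyl bromide 5) are introduced only after the thermal step so that they cannot rearrange themselves.

**Aldehyde 14 to 3-hydroxy-5-methoxybenzaldehyde 7.** The O–allyl bond is cut to the silyl ether 12, and the C2–prenyl bond is cut to the aryl anion of silyl ether 8 and prenyl bromide 2. Electrophilic halogenation of 7 would have to choose between two similarly activated positions. Directed lithiation is preferred because the masked aldehyde and the methoxy group cooperate at C2 while a bulky silyl ether shields the other two positions. The price is one protecting-group exchange, from silyl to allyl.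

## Roads not taken

**Alternative 1: ring B carried as a cyclohexanedione and aromatised late.** Ring B would be cut through two C–C bonds and built onto a preformed benzofuran. Dimethyl malonate adds to the benzofuranyl enone A2 at the carbon that becomes C1', the methyl ketone enolate closes onto one malonate ester, and saponification with decarboxylation gives the symmetric dione A1. The key step is robust classical chemistry, and the benzofuran is never exposed to an electrophilic oxidant while a prenyl alkene is present. The weak points lie after it. The two carbonyl oxygens of A1 are equivalent and must become one methoxy and one hydroxyl. The prenyl group must go to C4 of the dione (next to the aryl-bearing carbon), whereas the acidic position is C2 between the carbonyls. Alkylating a mono-enol ether at the alpha' carbon would place the prenyl group next to the oxygen that becomes the free phenol, which is the wrong isomer. The carbocycle then has to be dehydrogenated in the presence of two alkenes and an electron-rich benzofuran. The benzofuran half with its C7 reverse-prenyl group still has to be made, so nothing is saved in ring A. The chosen plan buys ring B as an aromatic compound with the oxygens already differentiated and needs no carbocycle aromatisation. Against the robust key step of this alternative it has to set a shorter and regiochemically unambiguous path to ring B.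

**Alternative 2: ring A annulated onto a furan through an acylketene.** The C3a–C4 bond would be cut. Heating the acyl Meldrum's acid A4 releases acetone and CO2, the acylketene carbon bonds to the furan beta carbon, and tautomerisation gives A3, the 5'-O-silyl ether of the target, with ring A hydroxyls free and the reverse-prenyl group placed by connectivity. The end game is clearly better than in the chosen plan: one desilylation instead of five steps, and no protecting group on ring A. The weak points are the precursor and the selectivity of the key step. A4 requires a 2-aryl-5-alkylfuran with a quaternary reverse-prenyl carbon next to a ketone, which takes several steps. The acylketene has a vinyl group four atoms away and a prenyl alkene in the same molecule, so intramolecular cycloaddition and ene pathways compete with attack on the less nucleophilic furan beta position. The product is also formed hot with a free hydroxyl ortho to the reverse-prenyl alkene. The chosen plan answers with a key step that has precedent on its exact substrate class and with ring A bought as phloroacetophenone.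

**Alternative 3: biomimetic oxidative cyclisation of a 2-hydroxystilbene.** Only the O1–C2 bond would be cut. PhI(OAc)2 oxidises the E-stilbene A6, whose only free phenol is the future O1, and the furan closes with loss of two hydrogens to give the tris(silyl ether) A5. This road is shorter than the chosen one. It carries no extra carbon that must later be removed, creates no transient stereocentres, and joins two aromatic halves by a standard olefination. In step economy it is better, and the chosen plan cannot match it there. Its weakness is the site of oxidation. The oxidant meets a free, very electron-rich phenol that has two ortho alkenes, the stilbene and the 1,1-dimethylallyl group. Closure onto the latter (a five-membered ring through the same oxygen) and dearomatisation of the phloroglucinol ring compete directly with the desired closure, and nothing in the substrate biases the choice. The chosen plan uses the same oxidant but on a molecule without free phenols and directs it to an enol ether carbon. It pays for this selectivity argument with the ester detour.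

Key step: step 9

Remarks on the chemistry. The target is achiral; compounds 16–21 are racemic, and the SMILES of 18–21 show one enantiomer of the relative configuration. The orthoester 18 is assumed to be hydrolysed to the methyl ester during aqueous work-up. "Ar" in names stands for 5-(allyloxy)-3-methoxy-2-(3-methylbut-2-enyl)phenyl.

## Route

Step 1
Reactants: 1 2',4',6'-trihydroxyacetophenone; 2 prenyl bromide
Product: 3 1-[2,6-dihydroxy-4-(3-methylbut-2-enyloxy)phenyl]ethanone
Conditions: prenyl bromide (1.05 equiv), K2CO3 (1.1 equiv), acetone, rt to 45 °C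
Reagents that add atoms: prenyl bromide (2), CC(C)=CCBr
Why: Williamson etherification at the 4-hydroxyl, the most acidic one and the only one not held in a hydrogen bond to the carbonyl; anhydrous K2CO3 in acetone with one equivalent of bromide favours O- over C-alkylation and mono- over bis-alkylation.

Step 2
Reactants: 3 1-[2,6-dihydroxy-4-(3-methylbut-2-enyloxy)phenyl]ethanone
Product: 4 1-[2,4,6-trihydroxy-3-(2-methylbut-3-en-2-yl)phenyl]ethanone
Conditions: PhNEt2, 190 °C, Ar
Reagents that add atoms: none
Why: Aromatic Claisen rearrangement: the [3,3] shift delivers the inverted allyl unit (1,1-dimethylallyl) to an ortho carbon, the two ortho carbons being equivalent, and the dienone enolises; the para carbon bears the acetyl group, so a further Cope shift cannot lead to an aromatic linear-prenyl isomer.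

Step 3
Reactants: 4 1-[2,4,6-trihydroxy-3-(2-methylbut-3-en-2-yl)phenyl]ethanone; 5 allyl bromide
Product: 6 1-[4,6-bis(allyloxy)-2-hydroxy-3-(2-methylbut-3-en-2-yl)phenyl]ethanone
Conditions: allyl bromide (2.3 equiv), K2CO3, acetone, reflux
Reagents that add atoms: allyl bromide (5), C=CCBr
Why: Williamson etherification of the 4- and 6-hydroxyls; the 2-hydroxyl is wedged between the acetyl group and the quaternary carbon and ends up locked in the hydrogen bond to the carbonyl, so it should stay free as the future O1.

Step 4
Reactants: 7 3-hydroxy-5-methoxybenzaldehyde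
Product: 8 3-methoxy-5-(triisopropylsilyloxy)benzaldehyde
Conditions: i-Pr3SiCl, imidazole, DMF, rt
Reagents that add atoms: triisopropylsilyl chloride, CC(C)[Si](Cl)(C(C)C)C(C)C
Why: Standard silylation of a phenol; the triisopropylsilyl ether is chosen because it is bulky and non-coordinating and therefore shields both of its ortho positions in the lithiation that follows.

Step 5
Reactants: 8 3-methoxy-5-(triisopropylsilyloxy)benzaldehyde; 2 prenyl bromide
Product: 12 3-methoxy-2-(3-methylbut-2-enyl)-5-(triisopropylsilyloxy)benzaldehyde, via lithium α-amino alkoxide 9 (not isolated), via ortho-lithiated α-amino alkoxide 10 (not isolated), via C2-prenylated α-amino alkoxide 11 (not isolated)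
Conditions: LiN(Me)CH2CH2NMe2 (from MeNHCH2CH2NMe2 and n-BuLi), THF, −20 °C; n-BuLi (2.5 equiv), −20 °C; prenyl bromide (excess), −78 °C to rt; cold 1 M HCl
Reagents that add atoms: prenyl bromide (2), CC(C)=CCBr
Why: α-Amino alkoxide directed ortho-lithiation with in situ protection of the aldehyde: the chelating amino alkoxide and the methoxy group together direct n-BuLi to C2, the silyl ether blocks C4 and C6, the aryllithium attacks prenyl bromide at its primary carbon, and acidic work-up collapses the hemiaminal back to the aldehyde.

Step 6
Reactants: 12 3-methoxy-2-(3-methylbut-2-enyl)-5-(triisopropylsilyloxy)benzaldehyde; 5 allyl bromide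
Product: 14 5-(allyloxy)-3-methoxy-2-(3-methylbut-2-enyl)benzaldehyde, via free phenol 13 (not isolated)
Conditions: TBAF, THF, 0 °C; then allyl bromide, rt
Reagents that add atoms: allyl bromide (5), C=CCBr
Why: Fluoride desilylation gives the tetrabutylammonium phenoxide, which is O-allylated in the same flask (Williamson); the allyl ether tolerates the hydroxide, acid and trivalent iodine to come and matches the ring A protecting groups.

Step 7
Reactants: 6 1-[4,6-bis(allyloxy)-2-hydroxy-3-(2-methylbut-3-en-2-yl)phenyl]ethanone; 14 5-(allyloxy)-3-methoxy-2-(3-methylbut-2-enyl)benzaldehyde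
Product: 15 (E)-1-[4,6-bis(allyloxy)-2-hydroxy-3-(2-methylbut-3-en-2-yl)phenyl]-3-Ar-prop-2-en-1-one
Conditions: KOH, EtOH–H2O, rt; then aq HCl
Reagents that add atoms: none
Why: Claisen–Schmidt condensation of a methyl ketone with an aldehyde that has no α-hydrogen; dehydration of the aldol gives the E-enone conjugated to ring B, and none of the ethers or alkenes reacts with aqueous hydroxide at room temperature.

Step 8
Reactants: 15 (E)-1-[4,6-bis(allyloxy)-2-hydroxy-3-(2-methylbut-3-en-2-yl)phenyl]-3-Ar-prop-2-en-1-one
Product: 16 5,7-bis(allyloxy)-2-Ar-8-(2-methylbut-3-en-2-yl)chroman-4-one (racemic)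
Conditions: NaOAc, EtOH, reflux
Reagents that add atoms: none
Why: Chalcone–flavanone isomerisation by 6-endo-trig oxa-Michael addition of the 2'-phenoxide; the 6'-alkoxy group favours the closed form, and C2 is formed as a racemate because nothing chiral is present.

Step 9
Reactants: 16 5,7-bis(allyloxy)-2-Ar-8-(2-methylbut-3-en-2-yl)chroman-4-one (racemic)
Product: 19 methyl trans-4,6-bis(allyloxy)-2-Ar-7-(2-methylbut-3-en-2-yl)-2,3-dihydrobenzofuran-3-carboxylate (racemic), via methyl enol ether 17 (not isolated), via trimethyl orthoester 18 (not isolated)
Conditions: PhI(OAc)2 (1.2 equiv), H2SO4 (cat.), HC(OMe)3, 0 °C to rt; aq NaHCO3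
Reagents that add atoms: trimethyl orthoformate, COC(OC)OC; water, O
Why: Acidic orthoformate turns 16 into its dimethyl ketal in equilibrium with enol ether 17; PhI(OAc)2 activated by H2SO4 bonds to C3 of 17 anti to the equatorial C2 aryl group and methanol restores the ketal at C4. In this trans-diequatorial 3-iodanyl ketal the C4–C4a bond is antiperiplanar to the C3–I bond, so ring A shifts from C4 to C3 as iodobenzene leaves, forming the C3–C3a bond and a dimethoxycarbenium ion that takes up methanol to give orthoester 18, which work-up hydrolyses to 19. The closest known reaction is the oxidative ring contraction of flavanones to methyl 2-aryl-2,3-dihydrobenzofuran-3-carboxylates by trivalent iodine or trivalent thallium in trimethyl orthoformate, a semipinacol-type 1,2-aryl shift. The five-membered O1–C2–C3–C3a–C7a ring is closed by contraction of the existing pyranone through this shift and not by an exo or endo cyclisation. C2 keeps its configuration and C3 is set by inversion at the iodine-bearing carbon, which puts CO2Me trans to the C2 aryl group; this is also the more stable arrangement, so any epimerisation through the enol leads to the same isomer. The step needs ring A to migrate in preference to ring B (isoflavone path) and to simple loss of HX (flavone path): the ketal stabilises the migration origin as a dialkoxycarbenium ion, C4a is ortho, ortho and para to three oxygens, and the equatorial ring B cannot align with the C3–I bond. It also needs the oxidant to choose the enol ether over the allyl, 1,1-dimethylallyl and prenyl alkenes, which follows from the much higher nucleophilicity of the enol ether; the acid is kept catalytic and cold to spare the prenyl group.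

Step 10
Reactants: 19 methyl trans-4,6-bis(allyloxy)-2-Ar-7-(2-methylbut-3-en-2-yl)-2,3-dihydrobenzofuran-3-carboxylate (racemic)
Product: 20 methyl 4,6-bis(allyloxy)-2-Ar-7-(2-methylbut-3-en-2-yl)-3-(phenylselanyl)-2,3-dihydrobenzofuran-3-carboxylate (racemic; PhSe trans to the C2 aryl group)
Conditions: LiN(i-Pr)2, THF, −78 °C; PhSeCl, −78 °C
Reagents that add atoms: phenylselenyl chloride, Cl[Se]c1ccccc1
Why: α-Selenation of the lithium ester enolate; PhSeCl approaches the face opposite the C2 aryl group, which sets the new quaternary centre with selenium cis to H-2 as the later syn elimination requires, and the in-plane C2–O1 bond of the five-membered ring overlaps poorly with the enolate so that the aryloxide is not expelled at −78 °C.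

Step 11
Reactants: 20 methyl 4,6-bis(allyloxy)-2-Ar-7-(2-methylbut-3-en-2-yl)-3-(phenylselanyl)-2,3-dihydrobenzofuran-3-carboxylate
Product: 22 methyl 4,6-bis(allyloxy)-2-Ar-7-(2-methylbut-3-en-2-yl)benzofuran-3-carboxylate, via selenoxide 21 (not isolated)
Conditions: mCPBA (1.05 equiv), CH2Cl2, −78 °C; i-Pr2NH, −78 °C to rt
Reagents that add atoms: none
Why: Selenoxide syn-elimination towards H-2, the only β-hydrogen, should give the aromatic furan below room temperature and erases both stereocentres; at −78 °C the peracid oxidises selenium far faster than the prenyl alkene, and the amine scavenges the selenenic acid.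

Step 12
Reactants: 22 methyl 4,6-bis(allyloxy)-2-Ar-7-(2-methylbut-3-en-2-yl)benzofuran-3-carboxylate
Product: 23 4,6-bis(allyloxy)-2-Ar-7-(2-methylbut-3-en-2-yl)benzofuran-3-carboxylic acid
Conditions: KOH, EtOH–H2O, 80 °C; then aq HCl to pH 4, 0 °C
Reagents that add atoms: potassium hydroxide, [K+].[OH-]
Why: Saponification of a hindered aromatic methyl ester by acyl–oxygen cleavage; aryl allyl ethers and the C-bound allylic groups are inert to hot aqueous-alcoholic hydroxide.

Step 13
Reactants: 23 4,6-bis(allyloxy)-2-Ar-7-(2-methylbut-3-en-2-yl)benzofuran-3-carboxylic acid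
Product: 24 4,6-bis(allyloxy)-2-Ar-7-(2-methylbut-3-en-2-yl)benzofuran
Conditions: Ag2CO3 (10 mol %), AcOH (5 mol %), DMSO, 120 °C
Reagents that add atoms: none
Why: Ag2CO3-catalysed protodecarboxylation of a heteroaromatic acid with two flanking substituents: the monovalent silver carboxylate loses CO2 to a C3-silver benzofuran that AcOH protonates; 120 °C is well below the temperature at which aryl allyl ethers undergo Claisen rearrangement.

Step 14
Reactants: 24 4,6-bis(allyloxy)-2-Ar-7-(2-methylbut-3-en-2-yl)benzofuran
Product: 25 2-[5-hydroxy-3-methoxy-2-(3-methylbut-2-enyl)phenyl]-7-(2-methylbut-3-en-2-yl)benzofuran-4,6-diol (CNP0169501.0)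
Conditions: Pd(PPh3)4 (5 mol %), morpholine, degassed THF, rt
Reagents that add atoms: none
Why: Tsuji–Trost deallylation: zerovalent palladium ionises the three aryl allyl ethers to π-allyl complexes that morpholine intercepts; the prenyl and 1,1-dimethylallyl groups are bound through carbon and have no leaving group, and the neutral medium avoids addition of the C6 hydroxyl to the neighbouring alkene.

## Compound list

1 | 2',4',6'-trihydroxyacetophenone | CC(=O)c1c(O)cc(O)cc1O | starting material
2 | prenyl bromide (1-bromo-3-methylbut-2-ene) | CC(C)=CCBr | starting material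
3 | 1-[2,6-dihydroxy-4-(3-methylbut-2-enyloxy)phenyl]ethanone | CC(=O)c1c(O)cc(OCC=C(C)C)cc1O | intermediate
4 | 1-[2,4,6-trihydroxy-3-(2-methylbut-3-en-2-yl)phenyl]ethanone | CC(=O)c1c(O)cc(O)c(C(C)(C)C=C)c1O | intermediate
5 | allyl bromide | C=CCBr | starting material
6 | 1-[4,6-bis(allyloxy)-2-hydroxy-3-(2-methylbut-3-en-2-yl)phenyl]ethanone | CC(=O)c1c(O)c(C(C)(C)C=C)c(OCC=C)cc1OCC=C | intermediate
7 | 3-hydroxy-5-methoxybenzaldehyde | COc1cc(O)cc(C=O)c1 | starting material
8 | 3-methoxy-5-(triisopropylsilyloxy)benzaldehyde | COc1cc(C=O)cc(O[Si](C(C)C)(C(C)C)C(C)C)c1 | intermediate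
9 | lithium α-amino alkoxide of 8 with N,N,N'-trimethylethylenediamine (not isolated) | [Li]OC(N(C)CCN(C)C)c1cc(OC)cc(O[Si](C(C)C)(C(C)C)C(C)C)c1 | intermediate
10 | C2-lithiated α-amino alkoxide (not isolated) | [Li]OC(N(C)CCN(C)C)c1cc(O[Si](C(C)C)(C(C)C)C(C)C)cc(OC)c1[Li] | intermediate
11 | C2-prenylated α-amino alkoxide (not isolated) | [Li]OC(N(C)CCN(C)C)c1cc(O[Si](C(C)C)(C(C)C)C(C)C)cc(OC)c1CC=C(C)C | intermediate
12 | 3-methoxy-2-(3-methylbut-2-enyl)-5-(triisopropylsilyloxy)benzaldehyde | O=Cc1cc(O[Si](C(C)C)(C(C)C)C(C)C)cc(OC)c1CC=C(C)C | intermediate
13 | 5-hydroxy-3-methoxy-2-(3-methylbut-2-enyl)benzaldehyde (present as its tetrabutylammonium phenoxide, not isolated) | O=Cc1cc(O)cc(OC)c1CC=C(C)C | intermediate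
14 | 5-(allyloxy)-3-methoxy-2-(3-methylbut-2-enyl)benzaldehyde | O=Cc1cc(OCC=C)cc(OC)c1CC=C(C)C | intermediate
15 | (E)-1-[4,6-bis(allyloxy)-2-hydroxy-3-(2-methylbut-3-en-2-yl)phenyl]-3-[5-(allyloxy)-3-methoxy-2-(3-methylbut-2-enyl)phenyl]prop-2-en-1-one | O=C(/C=C/c1cc(OCC=C)cc(OC)c1CC=C(C)C)c1c(O)c(C(C)(C)C=C)c(OCC=C)cc1OCC=C | intermediate
16 | 5,7-bis(allyloxy)-2-[5-(allyloxy)-3-methoxy-2-(3-methylbut-2-enyl)phenyl]-8-(2-methylbut-3-en-2-yl)chroman-4-one, racemic | O=C1CC(c2cc(OCC=C)cc(OC)c2CC=C(C)C)Oc2c(C(C)(C)C=C)c(OCC=C)cc(OCC=C)c12 | intermediate
17 | 5,7-bis(allyloxy)-2-[5-(allyloxy)-3-methoxy-2-(3-methylbut-2-enyl)phenyl]-4-methoxy-8-(2-methylbut-3-en-2-yl)-2H-chromene, racemic (not isolated) | COC1=CC(c2cc(OCC=C)cc(OC)c2CC=C(C)C)Oc2c(C(C)(C)C=C)c(OCC=C)cc(OCC=C)c12 | intermediate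
18 | trans-4,6-bis(allyloxy)-2-[5-(allyloxy)-3-methoxy-2-(3-methylbut-2-enyl)phenyl]-7-(2-methylbut-3-en-2-yl)-3-(trimethoxymethyl)-2,3-dihydrobenzofuran, racemic (not isolated) | COC(OC)(OC)[C@@H]1[C@@H](c2cc(OCC=C)cc(OC)c2CC=C(C)C)Oc2c(C(C)(C)C=C)c(OCC=C)cc(OCC=C)c21 | intermediate
19 | methyl trans-4,6-bis(allyloxy)-2-[5-(allyloxy)-3-methoxy-2-(3-methylbut-2-enyl)phenyl]-7-(2-methylbut-3-en-2-yl)-2,3-dihydrobenzofuran-3-carboxylate, racemic, drawn as (2S,3S) | COC(=O)[C@@H]1[C@@H](c2cc(OCC=C)cc(OC)c2CC=C(C)C)Oc2c(C(C)(C)C=C)c(OCC=C)cc(OCC=C)c21 | intermediate
20 | methyl 4,6-bis(allyloxy)-2-[5-(allyloxy)-3-methoxy-2-(3-methylbut-2-enyl)phenyl]-7-(2-methylbut-3-en-2-yl)-3-(phenylselanyl)-2,3-dihydrobenzofuran-3-carboxylate, racemic, PhSe trans to the C2 aryl group | COC(=O)[C@@]1([Se]c2ccccc2)[C@@H](c2cc(OCC=C)cc(OC)c2CC=C(C)C)Oc2c(C(C)(C)C=C)c(OCC=C)cc(OCC=C)c21 | intermediate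
21 | selenoxide of 20, mixture at selenium (not isolated) | COC(=O)[C@@]1([Se](=O)c2ccccc2)[C@@H](c2cc(OCC=C)cc(OC)c2CC=C(C)C)Oc2c(C(C)(C)C=C)c(OCC=C)cc(OCC=C)c21 | intermediate
22 | methyl 4,6-bis(allyloxy)-2-[5-(allyloxy)-3-methoxy-2-(3-methylbut-2-enyl)phenyl]-7-(2-methylbut-3-en-2-yl)benzofuran-3-carboxylate | COC(=O)c1c(-c2cc(OCC=C)cc(OC)c2CC=C(C)C)oc2c(C(C)(C)C=C)c(OCC=C)cc(OCC=C)c12 | intermediate
23 | 4,6-bis(allyloxy)-2-[5-(allyloxy)-3-methoxy-2-(3-methylbut-2-enyl)phenyl]-7-(2-methylbut-3-en-2-yl)benzofuran-3-carboxylic acid | OC(=O)c1c(-c2cc(OCC=C)cc(OC)c2CC=C(C)C)oc2c(C(C)(C)C=C)c(OCC=C)cc(OCC=C)c12 | intermediate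
24 | 4,6-bis(allyloxy)-2-[5-(allyloxy)-3-methoxy-2-(3-methylbut-2-enyl)phenyl]-7-(2-methylbut-3-en-2-yl)benzofuran | C=CC(C)(C)c1c(OCC=C)cc(OCC=C)c2cc(-c3cc(OCC=C)cc(OC)c3CC=C(C)C)oc12 | intermediate
25 | 2-[5-hydroxy-3-methoxy-2-(3-methylbut-2-enyl)phenyl]-7-(2-methylbut-3-en-2-yl)benzofuran-4,6-diol | C=CC(C)(C)c1c(O)cc(O)c2cc(-c3cc(O)cc(OC)c3CC=C(C)C)oc12 | target

## Step count and least certain steps

Total: 14 steps. Longest linear sequence: 11 steps (1 to 25 through steps 1–3 and 7–14; the branch from 7 through steps 4–6 and 7–14 is equally long).

**Step 9 (key step).** The most likely failures are three. Trivalent iodine or the acid may attack the prenyl alkene (oxidative methoxylation or addition of methanol). The very electron-rich rings may be iodinated or converted to iodonium salts once the carbonyl is masked. Enol ether formation may be sluggish because the carbonyl is a doubly vinylogous ester, which would let the flavone or isoflavone paths compete. The fallback keeps the same 1,2-shift of ring A but reaches it through a carbene instead of an iodonium intermediate, with no acid and no oxidant. Starting from 16, the lithium enolate (LiN(SiMe3)2, THF, −78 °C) is acylated with 2,2,2-trifluoroethyl trifluoroacetate to give 5,7-bis(allyloxy)-2-Ar-8-(2-methylbut-3-en-2-yl)-3-(trifluoroacetyl)chroman-4-one F1. Detrifluoroacetylative diazo transfer (MsN3, Et3N, MeCN) gives the 3-diazochroman-4-one F2. Irradiation of F2 in methanol brings about a Wolff rearrangement with ring contraction, and methanol traps the ketene as the methyl ester. After equilibration with NaOMe in MeOH to the trans isomer this is 19, where the route is rejoined.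

**Step 5.** Lithiation may occur at another ring position, or the excess n-BuLi may attack silicon, since the regiochemistry rests on cooperative direction and steric shielding and not on a blocking atom. The fallback fixes the site with a halogen. Starting from 7, para-selective bromination of the free phenol (Bu4NBr3, CH2Cl2–MeOH) should give 2-bromo-5-hydroxy-3-methoxybenzaldehyde F3, separable from any isomer. O-Allylation (allyl bromide, K2CO3) gives 5-(allyloxy)-2-bromo-3-methoxybenzaldehyde F4, and ethylene glycol with TsOH gives the dioxolane F5. Bromine–lithium exchange (n-BuLi, THF, −78 °C), transmetalation with CuBr·SMe2 and alkylation with prenyl bromide give the prenylated dioxolane F6. Dilute HCl in THF then releases 14, where the route is rejoined; steps 4–6 are bypassed.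

**Step 2.** The freshly formed 4-hydroxyl may add thermally to the neighbouring 1,1-dimethylallyl double bond (dihydrofuran formation or rearrangement of the side chain), or the prenyl ether may simply cleave. The fallback traps the phenols as they appear. Starting from 3, the rearrangement is run in PhNEt2 containing Ac2O and NaOAc, so that all three hydroxyls are acetylated and the product is 2,4,6-triacetoxy-3-(2-methylbut-3-en-2-yl)acetophenone F7. Methanolysis (K2CO3, MeOH, rt) returns 4.

**Step 1.** C-Prenylation of the phloroglucinol nucleus and bis-alkylation may erode the yield of the mono ether. The fallback avoids a free phenoxide: Mitsunobu etherification of 1 with 3-methylbut-2-en-1-ol (PPh3, diisopropyl azodicarboxylate, THF, 0 °C) engages the most acidic hydroxyl and leads to 3 directly, without new intermediates.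

**Step 10.** Selenation at the hindered, fully substituted C3 may be slow, and on warming the enolate may open the ring by expelling the aryloxide. The fallback removes the carboxyl carbon and introduces the double bond in one oxidative step. Starting from 19, saponification (KOH, EtOH–H2O) gives trans-4,6-bis(allyloxy)-2-Ar-7-(2-methylbut-3-en-2-yl)-2,3-dihydrobenzofuran-3-carboxylic acid F8. Oxidative decarboxylation with Pb(OAc)4 and catalytic Cu(OAc)2 in benzene–pyridine at 80 °C generates the benzylic C3 radical, which divalent copper oxidises with loss of H-2, giving 24 directly; steps 10–13 are bypassed.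

## Further compounds

F1 | step 9 | 5,7-bis(allyloxy)-2-[5-(allyloxy)-3-methoxy-2-(3-methylbut-2-enyl)phenyl]-8-(2-methylbut-3-en-2-yl)-3-(trifluoroacetyl)chroman-4-one (racemic) | O=C1C(C(=O)C(F)(F)F)C(c2cc(OCC=C)cc(OC)c2CC=C(C)C)Oc2c(C(C)(C)C=C)c(OCC=C)cc(OCC=C)c12
F2 | step 9 | 5,7-bis(allyloxy)-2-[5-(allyloxy)-3-methoxy-2-(3-methylbut-2-enyl)phenyl]-3-diazo-8-(2-methylbut-3-en-2-yl)chroman-4-one (racemic) | O=C1C(=[N+]=[N-])C(c2cc(OCC=C)cc(OC)c2CC=C(C)C)Oc2c(C(C)(C)C=C)c(OCC=C)cc(OCC=C)c12
F3 | step 5 | 2-bromo-5-hydroxy-3-methoxybenzaldehyde | O=Cc1cc(O)cc(OC)c1Br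
F4 | step 5 | 5-(allyloxy)-2-bromo-3-methoxybenzaldehyde | O=Cc1cc(OCC=C)cc(OC)c1Br
F5 | step 5 | 2-[5-(allyloxy)-2-bromo-3-methoxyphenyl]-1,3-dioxolane | C=CCOc1cc(OC)c(Br)c(C2OCCO2)c1
F6 | step 5 | 2-[5-(allyloxy)-3-methoxy-2-(3-methylbut-2-enyl)phenyl]-1,3-dioxolane | C=CCOc1cc(OC)c(CC=C(C)C)c(C2OCCO2)c1
F7 | step 2 | 2,4,6-triacetoxy-3-(2-methylbut-3-en-2-yl)acetophenone | CC(=O)Oc1cc(OC(C)=O)c(C(C)(C)C=C)c(OC(C)=O)c1C(C)=O
F0 | step 1 | none | none
F8 | step 10 | trans-4,6-bis(allyloxy)-2-[5-(allyloxy)-3-methoxy-2-(3-methylbut-2-enyl)phenyl]-7-(2-methylbut-3-en-2-yl)-2,3-dihydrobenzofuran-3-carboxylic acid (racemic) | OC(=O)[C@@H]1[C@@H](c2cc(OCC=C)cc(OC)c2CC=C(C)C)Oc2c(C(C)(C)C=C)c(OCC=C)cc(OCC=C)c21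
A1 | alternative 1 | 5-[4,6-bis(methoxymethoxy)-7-(2-methylbut-3-en-2-yl)benzofuran-2-yl]cyclohexane-1,3-dione | O=C1CC(=O)CC(C1)c1cc2c(OCOC)cc(OCOC)c(C(C)(C)C=C)c2o1
A2 | alternative 1 | (E)-4-[4,6-bis(methoxymethoxy)-7-(2-methylbut-3-en-2-yl)benzofuran-2-yl]but-3-en-2-one | CC(=O)/C=C/c1cc2c(OCOC)cc(OCOC)c(C(C)(C)C=C)c2o1
A3 | alternative 2 | 2-[3-methoxy-2-(3-methylbut-2-enyl)-5-(triisopropylsilyloxy)phenyl]-7-(2-methylbut-3-en-2-yl)benzofuran-4,6-diol | C=CC(C)(C)c1c(O)cc(O)c2cc(-c3cc(O[Si](C(C)C)(C(C)C)C(C)C)cc(OC)c3CC=C(C)C)oc12
A4 | alternative 2 | 5-{2-[5-(3-methoxy-2-(3-methylbut-2-enyl)-5-(triisopropylsilyloxy)phenyl)furan-2-yl]-3,3-dimethylpent-4-enoyl}-2,2-dimethyl-1,3-dioxane-4,6-dione (racemic) | CC1(C)OC(=O)C(C(=O)C(c2ccc(-c3cc(O[Si](C(C)C)(C(C)C)C(C)C)cc(OC)c3CC=C(C)C)o2)C(C)(C)C=C)C(=O)O1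
A5 | alternative 3 | 2-[3-methoxy-2-(3-methylbut-2-enyl)-5-(triisopropylsilyloxy)phenyl]-7-(2-methylbut-3-en-2-yl)-4,6-bis(triisopropylsilyloxy)benzofuran | C=CC(C)(C)c1c(O[Si](C(C)C)(C(C)C)C(C)C)cc(O[Si](C(C)C)(C(C)C)C(C)C)c2cc(-c3cc(O[Si](C(C)C)(C(C)C)C(C)C)cc(OC)c3CC=C(C)C)oc12
A6 | alternative 3 | (E)-2-{2-[3-methoxy-2-(3-methylbut-2-enyl)-5-(triisopropylsilyloxy)phenyl]vinyl}-6-(2-methylbut-3-en-2-yl)-3,5-bis(triisopropylsilyloxy)phenol | C=CC(C)(C)c1c(O)c(/C=C/c2cc(O[Si](C(C)C)(C(C)C)C(C)C)cc(OC)c2CC=C(C)C)c(O[Si](C(C)C)(C(C)C)C(C)C)cc1O[Si](C(C)C)(C(C)C)C(C)C
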